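## Structural features

Eryvarin F is a 4H-chromen-4-one (rings A and C) that carries ring B on an oxygen rather than on carbon: C3 of the pyrone is joined to C1' of a 2',4'-dihydroxyphenyl ring through an ether bridge. Ring A bears a hydroxyl at C7 flanked by 3-methylbut-2-enyl (prenyl) groups at C6 and C8, and C2 of ring C is unsubstituted. There is no stereocentre and no stereogenic double bond, so the problems are regiochemistry and chemoselectivity. The fragile parts are the two trisubstituted alkenes next to a free phenol (acid closes them to chromans, electrophilic oxidants epoxidise them), the oxidisable resorcinol of ring B, and C2 of the pyrone, which hydroxide or alkoxide can attack with ring opening. The real difficulty is the C3–O–C1' ether: the nucleophile is an enolic oxygen, and the aryl partner would be a 1,2,4-trioxygenated benzene, too electron-rich for nucleophilic aromatic substitution and a hindered, poor partner for metal-mediated O-arylation. The key step turns this around: O3 is alkylated at an sp3 carbon, and ring B is then grown on it from a four-carbon acyl chain (C1', C2', C5', C6') and a two-carbon ynol ether (C3', C4'), whose polarity puts the hydroxyl at C2' and the silyloxy group at C4'. The second difficulty, two prenyl groups on ring A without O-alkylation or isomer mixtures, is eased because C6 and C8 are exactly the two positions activated by both oxygens of a resorcinol ketone.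

## Logic of the disconnections

22 to 21. The O7–Si and O4'–Si bonds are cut. Both phenols that would interfere with ketene chemistry are thereby masked by one kind of group, while the 2'-hydroxyl needs no mask because it is created by the annulation itself. The forward step must be neither acidic (prenyl next to phenol) nor strongly basic (pyrone C2), which points to buffered fluoride.

21 to 13 and 16. The bonds C2'–C3', C4'–C5' and C1'–C2' of ring B are cut. The aryl–oxygen bond then never has to be formed, because the ether oxygen sits on the sp3 carbon of a but-2-enoyl chain. A whole aromatic ring with two phenolic oxygens is reduced to a C4 acyl chloride and a C2 ynol ether. The forward step must generate a vinylketene in the presence of two prenyl groups and a pyrone, and must join the two partners with one regiochemistry only.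

16 to 14. The O–Si bond and the C≡C bond are cut, leading back through 15 to a two-carbon ester. The demand is a clean double bromine–lithium exchange and silylation on oxygen, not on carbon.

13 to 12 to 11. The C–Cl bond and then the ester O–CH3 bond are cut. This is where the precursor design is tightened: both operations must be close to neutral, because hydroxide would attack C2 of the pyrone and the aryl silyl ether, and free HCl would attack the prenyl groups. A tin hydroxide for the ester and a chloroenamine for the chloride meet this.

11 to 9 and 10. The O3–CH2 bond is cut. This is the simple SN2 step that replaces the O-arylation, and it needs only that the enolic hydroxyl be the sole free acidic group, which the hindered silyl ether at O7 ensures.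

9 to 7. The C3–O bond is cut, through 8. The oxygen is to be introduced at the electron-poor C2=C3 bond in the presence of two electron-rich alkenes, so the forward oxidant must be nucleophilic.

7 to 5. The bonds C2–C3 and O1–C2 are cut, through 6. This removes one carbon and ring C, and leaves an ortho-hydroxy methyl ketone. The forward step needs the chelated 2-hydroxyl free and the 4-oxygen protected.

5 to 3 and 4. The two aryl–CH2 bonds at the future C6 and C8 are cut. Regiochemistry is moved back to the placing of two iodine atoms. The forward coupling must deliver the allyl unit through its unsubstituted terminus.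

3 to 2 to 1. The O–Si bond and the two C–I bonds are cut. In 1 the positions to be iodinated are the only ones activated by both hydroxyls, and the hydroxyl to be silylated is the only one not held in a hydrogen bond.

## Other disconnections considered

Alternative 1: The cut is at C3–O (the ether bond) and C2–O1 of ring C. Ring B stays intact as 2,4-bis(methoxymethoxy)phenol A3, and rings A and C are reduced to 1-[2-fluoro-4-(methoxymethoxy)-3,5-bis(3-methylbut-2-enyl)phenyl]prop-2-yn-1-one A2.
- Forward step: a cationic monovalent gold catalyst activates A2, an N-oxide delivers oxygen to the terminal alkyne carbon, and the 1,3-dicarbonyl gold carbene at C3 inserts into the O–H bond of A3 to give the chelated enol A1. Displacement of fluoride by the enol oxygen then closes ring C, and acid removes three acetals.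
- In favour: like the chosen plan it avoids O-arylation, since the ether is made by a carbene on the chromone side; on this central point it is the equal of the chosen plan. It is more convergent, because ring B enters as one finished piece and no ynol ether is needed; on convergence and on the availability of the ring B building block it is the better plan.
- Against: an electrophilic gold carbene is generated next to two prenyl alkenes (cyclopropanation) and in the presence of a very electron-rich arene (C–H insertion ortho to the hydroxyl of A3 instead of O–H insertion), and the N-oxide can oxidise the carbene a second time. The ketoaldehyde can lose its formyl group under the base needed for fluoride displacement. The last step is acidic acetal cleavage beside prenyl groups and a free phenol, where the chosen plan ends with fluoride.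
- Step economy: the count should be about the same, with a slightly shorter longest sequence. The chosen plan is preferred for chemoselectivity, not for length.

Alternative 2: The cut is at C4a–C8a and C5–C6 of ring A.
- Forward step: the diene A5, a 1-methoxy-1,3-bis(trimethylsilyloxy)diene carrying both prenyl groups, adds to the terminal ynone 1-[2,4-bis(methoxymethoxy)phenoxy]but-3-yn-2-one A6 in a Diels–Alder reaction. Loss of methanol and of the silyl groups aromatises ring A to the ketone A4, which still needs a one-carbon insertion to close ring C and then deprotection.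
- In favour: both prenyl groups come from plain enolate alkylation of an acetoacetate, so neither tin nor palladium is used and the substitution pattern of ring A is fixed by the cycloaddition; on reagent economy and on avoiding toxic tin it is the better plan. The ether is again made by alkylation at sp3 carbon (phenoxide on a haloacetyl unit), so on the central ether problem it is the equal of the chosen plan.
- Against: the diene is substituted at C2 and at its reacting terminus C4, which disfavours the s-cis form and slows the addition. A6 is a base-sensitive Michael acceptor with acidic α-hydrogens. A4 has two free phenols next to prenyl groups, so the one-carbon closure (formamide acetals methylate the 4-hydroxyl; Lewis acid variants threaten chroman formation) needs extra protection. The end is again acidic.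
- Step economy: two short branches give a shorter longest sequence, but protection steps after the key step should bring the total to roughly that of the chosen plan. Mechanistically it builds ring A, which can be bought with both oxygens and the acyl carbon in place, whereas the chosen plan builds the ring that is hard to attach.

Alternative 3: The cut is at C7–C8, C4a–C8a and C6–C7 of ring A.
- Forward step: the same type of annulation as in the chosen plan. (E)-7-Methylocta-2,6-dienoyl chloride A8 and a tertiary amine give a vinylketene, which combines with the internal ynol ether triisopropyl(5-methylhex-4-en-1-ynyloxy)silane A9 by [2+2] addition, four-electron opening and six-electron closure to give the phenol A7.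
- In favour: both prenyl groups are placed with full regiocontrol and without tin, and the two oxygens of ring A emerge differentiated (free at C7, silylated at the future O1). A substituted siloxyalkyne such as A9 is a more stable and better documented partner than the parent 16; on this point the alternative is the better of the two.
- Against: A7 has neither the C4 carbon nor ring C nor ring B. The acyl group must be introduced onto a prenylated, electron-rich arene (Friedel–Crafts or Fries conditions threaten the prenyl groups), and the ether problem of ring B is left wholly unsolved, so a second solution, most likely the chosen key step itself, would still be needed.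
- Step economy: it spends a benzannulation on a ring that 1 supplies ready-made, so it is clearly longer. Mechanistically it is equivalent to the chosen plan, but applied where it gains least.

Key step: step 10

Remark: 8, 18 and 20 form as racemates and are written as one enantiomer; their stereocentres disappear within the same step, and 22 has none.

## Steps

Step 1
Reactants: 1 1-(2,4-dihydroxyphenyl)ethanone (2,4-dihydroxyacetophenone)
Product: 2 1-(2,4-dihydroxy-3,5-diiodophenyl)ethanone
Conditions: NIS (2.1 equiv), MeCN, 0 °C → rt, dark
Reagents that add atoms: N-iodosuccinimide, O=C1CCC(=O)N1I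
Why: Electrophilic aromatic iodination; C3 and C5 are the only positions ortho or para to both hydroxyls, while C6 is meta to both and deactivated by the acetyl group, so the reaction should stop at the 3,5-diiodide.

Step 2
Reactants: 2 1-(2,4-dihydroxy-3,5-diiodophenyl)ethanone
Product: 3 1-[2-hydroxy-3,5-diiodo-4-(triisopropylsilyloxy)phenyl]ethanone
Conditions: TIPSOTf (1.05 equiv), 2,6-lutidine, CH2Cl2, −40 → 0 °C
Reagents that add atoms: triisopropylsilyl trifluoromethanesulfonate, CC(C)[Si](OS(=O)(=O)C(F)(F)F)(C(C)C)C(C)C
Why: O-silylation; the 4-hydroxyl is the more acidic and is not tied up in the hydrogen bond to the ketone, so one equivalent of the reactive silyl triflate should take it selectively despite the flanking iodines, leaving the chelated 2-hydroxyl for the later ring closure.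

Step 3
Reactants: 3 1-[2-hydroxy-3,5-diiodo-4-(triisopropylsilyloxy)phenyl]ethanone; 4 tributyl(3-methylbut-2-enyl)stannane
Product: 5 1-[2-hydroxy-3,5-bis(3-methylbut-2-enyl)-4-(triisopropylsilyloxy)phenyl]ethanone
Conditions: 4 (2.6 equiv), Pd(PPh3)4 (10 mol%), DMF, 90 °C
Reagents that add atoms: none
Why: Double Stille coupling; zerovalent palladium inserts into each C–I bond, the allylic stannane transmetalates, and reductive elimination at the unsubstituted allyl terminus should give the linear prenyl groups. After this step the silyl ether is flanked by two alkyl groups and sits on a less acidic phenol, which makes it robust for the rest of the route.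

Step 4
Reactants: 5 1-[2-hydroxy-3,5-bis(3-methylbut-2-enyl)-4-(triisopropylsilyloxy)phenyl]ethanone
Product: 7 6,8-bis(3-methylbut-2-enyl)-7-(triisopropylsilyloxy)chromen-4-one, via enaminone 6 (not isolated)
Conditions: Me2NCH(OMe)2 (3 equiv), toluene, 90 °C; then 1 M aq. HCl, CH2Cl2, rt
Reagents that add atoms: N,N-dimethylformamide dimethyl acetal, COC(OC)N(C)C
Why: Condensation of the methyl ketone with the formamide acetal gives enaminone 6; dilute acid then promotes conjugate addition of the 2-hydroxyl and loss of dimethylamine (addition–elimination), the standard chromone synthesis, under conditions too mild to cyclise the prenyl group ortho to that hydroxyl.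

Step 5
Reactants: 7 6,8-bis(3-methylbut-2-enyl)-7-(triisopropylsilyloxy)chromen-4-one
Product: 9 3-hydroxy-6,8-bis(3-methylbut-2-enyl)-7-(triisopropylsilyloxy)chromen-4-one, via 2,3-epoxychromanone 8 (not isolated)
Conditions: 30% aq. H2O2, 2 M aq. NaOH, CH2Cl2, 0 °C; then TsOH·H2O (cat.), CH2Cl2, rt
Reagents that add atoms: hydrogen peroxide, OO
Why: Weitz–Scheffer epoxidation; hydroperoxide adds to C2 of the enone and the enolate closes the (necessarily cis-fused, racemic) epoxide, a nucleophilic oxidation that leaves the electron-rich prenyl alkenes alone. Acid opens the epoxy acetal at C2 and loss of the C3 hydrogen gives the enol 9, which removes both stereocentres.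

Step 6
Reactants: 9 3-hydroxy-6,8-bis(3-methylbut-2-enyl)-7-(triisopropylsilyloxy)chromen-4-one; 10 methyl (E)-4-bromobut-2-enoate
Product: 11 methyl (E)-4-[4-oxo-6,8-bis(3-methylbut-2-enyl)-7-(triisopropylsilyloxy)chromen-3-yl]oxybut-2-enoate
Conditions: 10 (1.2 equiv), K2CO3, acetone, rt
Reagents that add atoms: none
Why: Williamson ether synthesis; the acidic enolic hydroxyl is the only free OH and displaces the primary allylic bromide by SN2, which forms the ether bond of the target at an sp3 carbon and leaves the E double bond untouched.

Step 7
Reactants: 11 methyl (E)-4-[4-oxo-6,8-bis(3-methylbut-2-enyl)-7-(triisopropylsilyloxy)chromen-3-yl]oxybut-2-enoate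
Product: 12 (E)-4-[4-oxo-6,8-bis(3-methylbut-2-enyl)-7-(triisopropylsilyloxy)chromen-3-yl]oxybut-2-enoic acid
Conditions: Me3SnOH (5 equiv), ClCH2CH2Cl, 70 °C; then cold 5% aq. HCl wash
Reagents that add atoms: trimethyltin hydroxide, C[Sn](C)(C)O
Why: Methyl ester cleavage with trimethyltin hydroxide, a nearly neutral acyl substitution; it avoids free hydroxide, which could open the pyrone at C2, cleave the aryl silyl ether or move the double bond out of conjugation.

Step 8
Reactants: 12 (E)-4-[4-oxo-6,8-bis(3-methylbut-2-enyl)-7-(triisopropylsilyloxy)chromen-3-yl]oxybut-2-enoic acid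
Product: 13 (E)-4-[4-oxo-6,8-bis(3-methylbut-2-enyl)-7-(triisopropylsilyloxy)chromen-3-yl]oxybut-2-enoyl chloride
Conditions: 1-chloro-N,N,2-trimethylprop-1-en-1-amine (1.2 equiv), CH2Cl2, 0 °C → rt; volatiles removed, used crude
Reagents that add atoms: 1-chloro-N,N,2-trimethylprop-1-en-1-amine, CC(C)=C(Cl)N(C)C
Why: Acid chloride formation with an α-chloroenamine; the acid adds to the keteniminium form and chloride displaces the amide, so no HCl is set free and the prenyl groups and the silyl ether are not endangered.

Step 9
Reactants: 14 ethyl 2,2-dibromoacetate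
Product: 16 ethynyloxy(triisopropyl)silane, via lithium ethynolate 15 (not isolated)
Conditions: t-BuLi (4.1 equiv), THF, −78 → 0 °C; then TIPSOTf, −78 → 0 °C
Reagents that add atoms: triisopropylsilyl trifluoromethanesulfonate, CC(C)[Si](OS(=O)(=O)C(F)(F)F)(C(C)C)C(C)C
Why: Ynolate synthesis by cleavage of an ester dianion; two bromine–lithium exchanges give first the bromo enolate and then the dianion, which expels ethoxide to form 15. The bulky silyl electrophile should react at oxygen to give the ynol silyl ether rather than at carbon.

Step 10
Reactants: 13 (E)-4-[4-oxo-6,8-bis(3-methylbut-2-enyl)-7-(triisopropylsilyloxy)chromen-3-yl]oxybut-2-enoyl chloride; 16 ethynyloxy(triisopropyl)silane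
Product: 21 3-[2-hydroxy-4-(triisopropylsilyloxy)phenoxy]-6,8-bis(3-methylbut-2-enyl)-7-(triisopropylsilyloxy)chromen-4-one, via vinylketene 17 (not isolated), via 4-vinylcyclobutenone 18 (not isolated), via dienylketene 19 (not isolated), via cyclohexa-2,4-dienone 20 (not isolated)
Conditions: 16 (2.5 equiv), Et3N (1.5 equiv), toluene, 13 added slowly at rt; then 90 °C
Reagents that add atoms: none
Why: The closest known reaction type is the Danheiser benzannulation of a vinylketene with a siloxyalkyne, here with the ketene made by dehydrochlorination of an unsaturated acid chloride. Et3N removes a γ-hydrogen of 13, acidified by the enoyl chloride and the adjacent oxygen, and loss of chloride gives vinylketene 17. The nucleophilic CH carbon of 16 bonds to the ketene carbonyl carbon and the oxygen-bearing carbon to the ketene α-carbon, a regiochemistry fixed by the polarisation of the ynol ether, so the [2+2] adduct is the 3-silyloxy-4-vinylcyclobutenone 18 (bonds C2'–C3' and C4'–C5'). On heating, 18 opens reversibly by four-electron electrocyclic ring opening to dienylketene 19, whose isomer with ketene and aryloxyvinyl group cis closes ring B by a thermal disrotatory six-electron electrocyclisation (bond C1'–C2') to dienone 20, and tautomerisation gives phenol 21. The former acyl carbon thus becomes C2' with its hydroxyl ortho to the ether oxygen, and the ynol carbon becomes C4' with the silyloxy group para to it, which is the pattern of ring B; no stereocentre is formed that survives, those of 18 and 20 being lost on aromatisation. The step needs the ynol ether to win over the prenyl alkenes, the pyrone double bond and a second ketene molecule as [2+2] partner, which its much higher nucleophilicity, its excess and the slow addition of 13 should secure. It also needs the new phenol not to be acylated, which the two-temperature protocol addresses, since 21 appears only on heating, after 13 and 17 have been consumed at room temperature.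

Step 11
Reactants: 21 3-[2-hydroxy-4-(triisopropylsilyloxy)phenoxy]-6,8-bis(3-methylbut-2-enyl)-7-(triisopropylsilyloxy)chromen-4-one
Product: 22 Eryvarin F, 3-(2,4-dihydroxyphenoxy)-7-hydroxy-6,8-bis(3-methylbut-2-enyl)chromen-4-one
Conditions: Bu4NF (3 equiv), AcOH (3 equiv), THF, 0 °C → rt
Reagents that add atoms: none
Why: Fluoride-induced cleavage of both aryl silyl ethers, driven by the Si–F bond; acetic acid keeps the medium from becoming basic, so the pyrone and the air-sensitive resorcinol are spared, and the absence of strong acid leaves the prenyl groups next to the freed 7-hydroxyl open-chain.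

## Compound list

1 | 1-(2,4-dihydroxyphenyl)ethanone (2,4-dihydroxyacetophenone) | CC(=O)c1ccc(O)cc1O | starting material
2 | 1-(2,4-dihydroxy-3,5-diiodophenyl)ethanone | CC(=O)c1cc(I)c(O)c(I)c1O | intermediate
3 | 1-[2-hydroxy-3,5-diiodo-4-(triisopropylsilyloxy)phenyl]ethanone | CC(=O)c1cc(I)c(O[Si](C(C)C)(C(C)C)C(C)C)c(I)c1O | intermediate
4 | tributyl(3-methylbut-2-enyl)stannane | CC(C)=CC[Sn](CCCC)(CCCC)CCCC | starting material
5 | 1-[2-hydroxy-3,5-bis(3-methylbut-2-enyl)-4-(triisopropylsilyloxy)phenyl]ethanone | CC(=O)c1cc(CC=C(C)C)c(O[Si](C(C)C)(C(C)C)C(C)C)c(CC=C(C)C)c1O | intermediate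
6 | (E)-3-(dimethylamino)-1-[2-hydroxy-3,5-bis(3-methylbut-2-enyl)-4-(triisopropylsilyloxy)phenyl]prop-2-en-1-one | CN(C)/C=C/C(=O)c1cc(CC=C(C)C)c(O[Si](C(C)C)(C(C)C)C(C)C)c(CC=C(C)C)c1O | intermediate
7 | 6,8-bis(3-methylbut-2-enyl)-7-(triisopropylsilyloxy)chromen-4-one | O=c1ccoc2c(CC=C(C)C)c(O[Si](C(C)C)(C(C)C)C(C)C)c(CC=C(C)C)cc12 | intermediate
8 | rac-cis-2,3-epoxy-6,8-bis(3-methylbut-2-enyl)-7-(triisopropylsilyloxy)chroman-4-one | O=C1[C@H]2O[C@H]2Oc2c(CC=C(C)C)c(O[Si](C(C)C)(C(C)C)C(C)C)c(CC=C(C)C)cc12 | intermediate
9 | 3-hydroxy-6,8-bis(3-methylbut-2-enyl)-7-(triisopropylsilyloxy)chromen-4-one | O=c1c(O)coc2c(CC=C(C)C)c(O[Si](C(C)C)(C(C)C)C(C)C)c(CC=C(C)C)cc12 | intermediate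
10 | methyl (E)-4-bromobut-2-enoate | COC(=O)/C=C/CBr | starting material
11 | methyl (E)-4-[4-oxo-6,8-bis(3-methylbut-2-enyl)-7-(triisopropylsilyloxy)chromen-3-yl]oxybut-2-enoate | COC(=O)/C=C/COc1coc2c(CC=C(C)C)c(O[Si](C(C)C)(C(C)C)C(C)C)c(CC=C(C)C)cc2c1=O | intermediate
12 | (E)-4-[4-oxo-6,8-bis(3-methylbut-2-enyl)-7-(triisopropylsilyloxy)chromen-3-yl]oxybut-2-enoic acid | OC(=O)/C=C/COc1coc2c(CC=C(C)C)c(O[Si](C(C)C)(C(C)C)C(C)C)c(CC=C(C)C)cc2c1=O | intermediate
13 | (E)-4-[4-oxo-6,8-bis(3-methylbut-2-enyl)-7-(triisopropylsilyloxy)chromen-3-yl]oxybut-2-enoyl chloride | O=C(Cl)/C=C/COc1coc2c(CC=C(C)C)c(O[Si](C(C)C)(C(C)C)C(C)C)c(CC=C(C)C)cc2c1=O | intermediate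
14 | ethyl 2,2-dibromoacetate | CCOC(=O)C(Br)Br | starting material
15 | lithium ethynolate | [Li+].[O-]C#C | intermediate
16 | ethynyloxy(triisopropyl)silane | C#CO[Si](C(C)C)(C(C)C)C(C)C | intermediate
17 | (3E)-4-[4-oxo-6,8-bis(3-methylbut-2-enyl)-7-(triisopropylsilyloxy)chromen-3-yl]oxybuta-1,3-dien-1-one | O=C=C/C=C/Oc1coc2c(CC=C(C)C)c(O[Si](C(C)C)(C(C)C)C(C)C)c(CC=C(C)C)cc2c1=O | intermediate
18 | rac-4-[(E)-2-[4-oxo-6,8-bis(3-methylbut-2-enyl)-7-(triisopropylsilyloxy)chromen-3-yl]oxyethenyl]-3-(triisopropylsilyloxy)cyclobut-2-en-1-one | O=C1C=C(O[Si](C(C)C)(C(C)C)C(C)C)[C@@H]1/C=C/Oc1coc2c(CC=C(C)C)c(O[Si](C(C)C)(C(C)C)C(C)C)c(CC=C(C)C)cc2c1=O | intermediate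
19 | (3E,5E)-6-[4-oxo-6,8-bis(3-methylbut-2-enyl)-7-(triisopropylsilyloxy)chromen-3-yl]oxy-3-(triisopropylsilyloxy)hexa-1,3,5-trien-1-one | O=C=C/C(O[Si](C(C)C)(C(C)C)C(C)C)=C\C=C\Oc1coc2c(CC=C(C)C)c(O[Si](C(C)C)(C(C)C)C(C)C)c(CC=C(C)C)cc2c1=O | intermediate
20 | rac-6-[4-oxo-6,8-bis(3-methylbut-2-enyl)-7-(triisopropylsilyloxy)chromen-3-yl]oxy-3-(triisopropylsilyloxy)cyclohexa-2,4-dien-1-one | O=C1C=C(O[Si](C(C)C)(C(C)C)C(C)C)C=C[C@@H]1Oc1coc2c(CC=C(C)C)c(O[Si](C(C)C)(C(C)C)C(C)C)c(CC=C(C)C)cc2c1=O | intermediate
21 | 3-[2-hydroxy-4-(triisopropylsilyloxy)phenoxy]-6,8-bis(3-methylbut-2-enyl)-7-(triisopropylsilyloxy)chromen-4-one | CC(C)=CCc1cc2c(=O)c(Oc3ccc(O[Si](C(C)C)(C(C)C)C(C)C)cc3O)coc2c(CC=C(C)C)c1O[Si](C(C)C)(C(C)C)C(C)C | intermediate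
22 | Eryvarin F, 3-(2,4-dihydroxyphenoxy)-7-hydroxy-6,8-bis(3-methylbut-2-enyl)chromen-4-one | CC(C)=CCc1cc2c(=O)c(Oc3ccc(O)cc3O)coc2c(CC=C(C)C)c1O | target

## Step count and least certain steps

Total step count: 11. Longest linear sequence: 10 (steps 1 to 8, 10 and 11); step 9 is a one-step branch.

**Step 10 (key step).** The most likely failure is loss of the ketene to side paths before it meets the ynol ether: dimerisation, acylation by remaining 13, or protonation of 16 by triethylammonium chloride, which would destroy the partner. A second risk is incomplete thermal opening of 18, or opening mainly to the dienylketene geometry that cannot cyclise. The fallback keeps the annulation but makes the same vinylketene without acid chloride, amine or ammonium salt, by the photochemical Wolff variant. It sets out from 9: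
- Conjugate addition of the enolic hydroxyl to but-3-yn-2-one (DABCO cat., CH2Cl2) should give (E)-4-[4-oxo-6,8-bis(3-methylbut-2-enyl)-7-(triisopropylsilyloxy)chromen-3-yl]oxybut-3-en-2-one F1.
- Trifluoroacetylation of its kinetic enolate (LiN(SiMe3)2, CF3CO2CH2CF3, THF, −78 °C) gives (E)-1,1,1-trifluoro-6-[4-oxo-6,8-bis(3-methylbut-2-enyl)-7-(triisopropylsilyloxy)chromen-3-yl]oxyhex-5-ene-2,4-dione F2.
- Diazo transfer with methanesulfonyl azide (Et3N, H2O, MeCN), with loss of the trifluoroacetyl group, gives (E)-1-diazo-4-[4-oxo-6,8-bis(3-methylbut-2-enyl)-7-(triisopropylsilyloxy)chromen-3-yl]oxybut-3-en-2-one F3.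
- Irradiation of F3 with 16 (Pyrex filter, CH2Cl2) should cause Wolff rearrangement with migration of the aryloxyvinyl group, which rejoins the route at 17 and proceeds through 18, 19 and 20 to 21 on warming.

**Step 9.** Deprotonation of the acidic α-hydrogen of 14 may compete with the first bromine–lithium exchange and lead to a brominated or doubly metalated ynolate; silylation on carbon and loss of the volatile, moisture-sensitive product on isolation are further risks. The fallback changes the mechanism from ester-dianion cleavage to a carbenoid rearrangement and sets out from 14. Reduction with i-Bu2AlH (CH2Cl2, −78 °C) should stop at 2,2-dibromoacetaldehyde F4. LiN(SiMe3)2 converts it into lithium 2,2-dibromoethenolate F5. n-BuLi then exchanges one bromine, and a 1,2-hydride shift of the Fritsch–Buttenberg–Wiechell type gives 15, which is silylated as in the route to 16.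

**Step 5.** Hydroxide may open the pyrone ring at C2 or attack the silyl ether faster than hydroperoxide epoxidises, and the acid isomerisation of 8 may be slow under conditions mild enough for the prenyl groups. The fallback moves the oxidation to a prenyl-free stage, where an electrophilic oxidant can be used, and sets out from 3:
- Condensation with tert-butoxybis(dimethylamino)methane (toluene, 60 °C) gives (E)-3-(dimethylamino)-1-[2-hydroxy-3,5-diiodo-4-(triisopropylsilyloxy)phenyl]prop-2-en-1-one F6.
- Dilute acid closes it to 6,8-diiodo-7-(triisopropylsilyloxy)chromen-4-one F7.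
- Dimethyldioxirane (acetone, 0 °C) gives rac-cis-2,3-epoxy-6,8-diiodo-7-(triisopropylsilyloxy)chroman-4-one F8, which TsOH (cat.) isomerises to 3-hydroxy-6,8-diiodo-7-(triisopropylsilyloxy)chromen-4-one F9.
- Double Stille coupling of F9 with 4 (Pd(PPh3)4, DMF, 90 °C) returns to 9.

**Step 3.** Allylic transposition during transmetalation or reductive elimination would give 1,1-dimethylallyl isomers, and oxidative addition at the iodide between the hydroxyl and the bulky silyl ether may be slow, which allows protodestannylation of 4 by the phenol. The fallback separates C–C bond formation from the substitution pattern of the alkene and sets out from 3. Stille coupling with allyltributylstannane (Pd(PPh3)4, DMF, 90 °C), which cannot give a regioisomer, leads to 1-[2-hydroxy-3,5-bis(prop-2-enyl)-4-(triisopropylsilyloxy)phenyl]ethanone F10. Cross-metathesis of F10 with 2-methylbut-2-ene (second-generation Grubbs catalyst, (H2IMes)(PCy3)Cl2Ru=CHPh, CH2Cl2, 40 °C) returns to 5.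

**Step 7.** The γ-aryloxy enoate may isomerise to the deconjugated enol ether, or acyl substitution may be too slow at a temperature the substrate tolerates. The fallback replaces acyl–oxygen cleavage by alkyl–oxygen cleavage and sets out from 9. Alkylation with tert-butyl (E)-4-bromobut-2-enoate (K2CO3, acetone, rt) gives tert-butyl (E)-4-[4-oxo-6,8-bis(3-methylbut-2-enyl)-7-(triisopropylsilyloxy)chromen-3-yl]oxybut-2-enoate F11. ZnBr2 (CH2Cl2, rt) removes the tert-butyl group as the alkene and, after aqueous work-up, returns to 12.

## Further compounds

F1 | step 10 | (E)-4-[4-oxo-6,8-bis(3-methylbut-2-enyl)-7-(triisopropylsilyloxy)chromen-3-yl]oxybut-3-en-2-one | CC(=O)/C=C/Oc1coc2c(CC=C(C)C)c(O[Si](C(C)C)(C(C)C)C(C)C)c(CC=C(C)C)cc2c1=O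
F2 | step 10 | (E)-1,1,1-trifluoro-6-[4-oxo-6,8-bis(3-methylbut-2-enyl)-7-(triisopropylsilyloxy)chromen-3-yl]oxyhex-5-ene-2,4-dione | FC(F)(F)C(=O)CC(=O)/C=C/Oc1coc2c(CC=C(C)C)c(O[Si](C(C)C)(C(C)C)C(C)C)c(CC=C(C)C)cc2c1=O
F3 | step 10 | (E)-1-diazo-4-[4-oxo-6,8-bis(3-methylbut-2-enyl)-7-(triisopropylsilyloxy)chromen-3-yl]oxybut-3-en-2-one | [N-]=[N+]=CC(=O)/C=C/Oc1coc2c(CC=C(C)C)c(O[Si](C(C)C)(C(C)C)C(C)C)c(CC=C(C)C)cc2c1=O
F4 | step 9 | 2,2-dibromoacetaldehyde | O=CC(Br)Br
F5 | step 9 | lithium 2,2-dibromoethenolate | [Li+].[O-]C=C(Br)Br
F6 | step 5 | (E)-3-(dimethylamino)-1-[2-hydroxy-3,5-diiodo-4-(triisopropylsilyloxy)phenyl]prop-2-en-1-one | CN(C)/C=C/C(=O)c1cc(I)c(O[Si](C(C)C)(C(C)C)C(C)C)c(I)c1O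
F7 | step 5 | 6,8-diiodo-7-(triisopropylsilyloxy)chromen-4-one | O=c1ccoc2c(I)c(O[Si](C(C)C)(C(C)C)C(C)C)c(I)cc12
F8 | step 5 | rac-cis-2,3-epoxy-6,8-diiodo-7-(triisopropylsilyloxy)chroman-4-one | O=C1[C@H]2O[C@H]2Oc2c(I)c(O[Si](C(C)C)(C(C)C)C(C)C)c(I)cc12
F9 | step 5 | 3-hydroxy-6,8-diiodo-7-(triisopropylsilyloxy)chromen-4-one | O=c1c(O)coc2c(I)c(O[Si](C(C)C)(C(C)C)C(C)C)c(I)cc12
F10 | step 3 | 1-[2-hydroxy-3,5-bis(prop-2-enyl)-4-(triisopropylsilyloxy)phenyl]ethanone | CC(=O)c1cc(CC=C)c(O[Si](C(C)C)(C(C)C)C(C)C)c(CC=C)c1O
F11 | step 7 | tert-butyl (E)-4-[4-oxo-6,8-bis(3-methylbut-2-enyl)-7-(triisopropylsilyloxy)chromen-3-yl]oxybut-2-enoate | CC(C)(C)OC(=O)/C=C/COc1coc2c(CC=C(C)C)c(O[Si](C(C)C)(C(C)C)C(C)C)c(CC=C(C)C)cc2c1=O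
A1 | alternative 1 | (E)-2-[2,4-bis(methoxymethoxy)phenoxy]-1-[2-fluoro-4-(methoxymethoxy)-3,5-bis(3-methylbut-2-enyl)phenyl]-3-hydroxyprop-2-en-1-one | O/C=C(\C(=O)c1cc(CC=C(C)C)c(OCOC)c(CC=C(C)C)c1F)Oc1ccc(OCOC)cc1OCOC
A2 | alternative 1 | 1-[2-fluoro-4-(methoxymethoxy)-3,5-bis(3-methylbut-2-enyl)phenyl]prop-2-yn-1-one | C#CC(=O)c1cc(CC=C(C)C)c(OCOC)c(CC=C(C)C)c1F
A3 | alternative 1 | 2,4-bis(methoxymethoxy)phenol | COCOc1ccc(O)c(OCOC)c1
A4 | alternative 2 | 2-[2,4-bis(methoxymethoxy)phenoxy]-1-[2,4-dihydroxy-3,5-bis(3-methylbut-2-enyl)phenyl]ethanone | COCOc1ccc(OCC(=O)c2cc(CC=C(C)C)c(O)c(CC=C(C)C)c2O)c(OCOC)c1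
A5 | alternative 2 | (1Z,3Z)-1-methoxy-7-methyl-2-(3-methylbut-2-enyl)-1,3-bis(trimethylsilyloxy)octa-1,3,6-triene | CO/C(O[Si](C)(C)C)=C(CC=C(C)C)/C(O[Si](C)(C)C)=C/CC=C(C)C
A6 | alternative 2 | 1-[2,4-bis(methoxymethoxy)phenoxy]but-3-yn-2-one | C#CC(=O)COc1ccc(OCOC)cc1OCOC
A7 | alternative 3 | 2,6-bis(3-methylbut-2-enyl)-3-(triisopropylsilyloxy)phenol | CC(C)=CCc1ccc(O[Si](C(C)C)(C(C)C)C(C)C)c(CC=C(C)C)c1O
A8 | alternative 3 | (E)-7-methylocta-2,6-dienoyl chloride | CC(C)=CCC/C=C/C(Cl)=O
A9 | alternative 3 | triisopropyl(5-methylhex-4-en-1-ynyloxy)silane | CC(C)=CCC#CO[Si](C(C)C)(C(C)C)C(C)C
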